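**Retrosynthetic overview**

1. The last bonds made are the seven O–Si cleavages and the outer aryl–Cα bond. That bond is cut to an aryltitanium and a D-serine-derived (S)-α-aryloxy aldehyde on one guaiacyl oxygen, so the third unit is added after the symmetric stage.
2. Feature used: in each inner arm Cβ carries H, the Cγ CH2OH and the ether oxygen of a syringyl ring, so it is C2 of a glyceric acid. The neighbouring benzylic Cα–OH is erythro to it (αS,βR). The two arms are exchanged by the C2 axis through the C8–C8′ bond of the 3,7-dioxabicyclo[3.3.0]octane.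
3. Key disconnection: both inner aryl–Cα bonds are cut at once, giving the C2-symmetric bis[(R)-α-aryloxy aldehyde] and two ArTi(OiPr)3 (non-chelating Felkin–Anh addition). The Cβ–O bonds come from a double Mitsunobu inversion of L-serine-derived (S)-glycerate on (−)-syringaresinol.
4. Rings: a temporary γ-lactone is made first (Evans succinate syn-aldol, reduction, lactonisation) and relays C8 to C8′ through a trans aldol. After its reductive opening both tetrahydrofuran rings are closed together in one acid step, and no ring is formed afterwards.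

Key step: step 17

Locants: core carbons are C7/C8/C9 and C7′/C8′/C9′ (lignan numbering). Arm carbons are Cα (benzylic), Cβ and Cγ. Ar = 4-(benzyloxy)-3,5-dimethoxyphenyl and TBS = tert-butyldimethylsilyl.

Assumption: the carbinol carbon C7′ made in step 7 is carried as an epimer mixture, because step 9 ionises it and sets it anew. Its descriptor is left open in 13 and 14.

**Route**

Step 1
Reactants: 1 syringaldehyde
Product: 2 4-(benzyloxy)-3,5-dimethoxybenzaldehyde
Conditions: BnBr, K2CO3, DMF, rt → 50 °C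
Reagents that add atoms: benzyl bromide, BrCc1ccccc1
Why: Williamson ether synthesis on the phenoxide masks the acidic phenol for the enolate and hydride steps that follow; no stereocentre is involved.

Step 2
Reactants: 3 mono-tert-butyl succinate; 4 (R)-4-benzyloxazolidin-2-one
Product: 6 tert-butyl 4-[(R)-4-benzyl-2-oxooxazolidin-3-yl]-4-oxobutanoate, via mixed pivalic anhydride 5 (not isolated)
Conditions: PivCl, Et3N, THF, −20 °C; then LiCl, 4, −20 °C → rt
Reagents that add atoms: pivaloyl chloride, CC(C)(C)C(=O)Cl (its acyl group stays only in 5)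
Why: N-acylation of the oxazolidinone by a mixed anhydride, which is attacked at the unhindered succinyl carbonyl with LiCl assistance, is a standard way to load the auxiliary and leaves the tert-butyl ester untouched.

Step 3
Reactants: 6 imide; 2 4-(benzyloxy)-3,5-dimethoxybenzaldehyde
Product: 8 tert-butyl (3R,4R)-3-[(R)-4-benzyl-2-oxooxazolidine-3-carbonyl]-4-Ar-4-hydroxybutanoate, via Z-boron enolate 7 (not isolated)
Conditions: Bu2BOTf, iPr2NEt, CH2Cl2, −78 → 0 °C; 2, −78 → 0 °C; then pH 7 buffer, MeOH, 30% H2O2, 0 °C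
Reagents that add atoms: dibutylboron triflate, CCCCB(CCCC)OS(=O)(=O)C(F)(F)F (its Bu2B group stays only in 7)
Why: Evans syn-aldol reaction, in which soft enolisation occurs at the imide and not at the ester, and the Zimmerman–Traxler chair of the Z-enolate, shielded on one face by the benzyl group of the (R)-auxiliary, sets C8 and C7 (3R,4R), while the bulky tert-butyl ester keeps the aldolate from lactonising.

Step 4
Reactants: 8 syn-aldol adduct
Product: 9 tert-butyl (3R,4R)-3-[(R)-4-benzyl-2-oxooxazolidine-3-carbonyl]-4-Ar-4-(TBSO)butanoate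
Conditions: TBSOTf, 2,6-lutidine, CH2Cl2, −78 → 0 °C
Reagents that add atoms: tert-butyldimethylsilyl triflate, CC(C)(C)[Si](C)(C)OS(=O)(=O)C(F)(F)F
Why: Silyl ether formation at the C7 hydroxyl is far faster than any attack on the tert-butyl ester at this temperature, and it blocks C7–O from taking part in the later lactonisation.

Step 5
Reactants: 9 silylated imide
Product: 10 tert-butyl (3S,4R)-4-Ar-4-(TBSO)-3-(hydroxymethyl)butanoate
Conditions: LiBH4, THF, 0 °C
Reagents that add atoms: none
Why: Reductive cleavage of an N-acyl oxazolidinone by LiBH4 takes the activated imide carbonyl to C9H2OH, releases the auxiliary for re-use and spares the tert-butyl ester; the geometry at C8 is unchanged (the descriptor changes only by priority).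

Step 6
Reactants: 10 hydroxy ester
Product: 11 (S)-4-[(R)-Ar(TBSO)methyl]dihydrofuran-2(3H)-one
Conditions: p-TsOH·H2O (cat.), CH2Cl2, 0 °C → rt
Reagents that add atoms: none
Why: Acid-catalysed lactonisation (5-exo-trig intramolecular transesterification) of a γ-hydroxy tert-butyl ester closes the C9–O–C9′ lactone, and the trialkoxybenzyl silyl ether, whose cation is only moderately stabilised, should tolerate catalytic anhydrous acid.

Step 7
Reactants: 11 lactone; 2 4-(benzyloxy)-3,5-dimethoxybenzaldehyde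
Product: 13 (3R,4S)-3-[Ar(hydroxy)methyl]-4-[(R)-Ar(TBSO)methyl]dihydrofuran-2(3H)-one (C7′ epimers), via lithium enolate 12 (not isolated)
Conditions: LiN(iPr)2, THF, −78 °C; 2, −78 °C; AcOH quench at −78 °C
Reagents that add atoms: lithium diisopropylamide, [Li]N(C(C)C)C(C)C (its lithium stays only in 12)
Why: Aldol addition of a butyrolactone lithium enolate, in which the aldehyde approaches the ring face anti to the large C4 substituent and so sets C8′ trans to C8, the relation that maps onto the cis-fused furofuran.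

Step 8
Reactants: 13 aldol lactone
Product: 14 (2S,3S)-2-[Ar(hydroxy)methyl]-3-[(R)-Ar(TBSO)methyl]butane-1,4-diol (C7′ epimers)
Conditions: LiAlH4, THF, 0 °C; aq potassium sodium tartrate
Reagents that add atoms: none
Why: Hydride reduction of the lactone to the 1,4-diol frees C9–OH and C9′–OH without touching C8, C8′, the silyl ether or the benzyl ethers.

Step 9
Reactants: 14 triol
Product: 15 4,4′-di-O-benzyl-(−)-syringaresinol, (1R,3aS,4R,6aS)-1,4-bis-Ar-tetrahydro-1H,3H-furo[3,4-c]furan
Conditions: 3 M aq HCl, THF, 0 °C → rt, stopped at full conversion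
Reagents that add atoms: none
Why: Acid-mediated double dehydrative etherification (SN1): both benzylic C–O bonds ionise to p-alkoxybenzyl cations and each is trapped 5-exo by the primary hydroxyl across the C8–C8′ bond, so the (8S,8′S) pair forces the cis ring fusion and kinetically places both aryl groups on the convex face (7R,7′R).

Step 10
Reactants: 15 dibenzyl ether
Product: 16 (−)-syringaresinol (7R,8S,7′R,8′S)
Conditions: H2 (1 atm), 10% Pd/C, EtOAc, rt
Reagents that add atoms: none
Why: Catalytic hydrogenolysis cleaves aryl benzyl ethers much faster than the cyclic benzylic ethers of the furofuran, so a short reaction at atmospheric pressure should free only the two phenols.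

Step 11
Reactants: 17 L-serine
Product: 19 methyl (S)-2,3-dihydroxypropanoate, via (S)-glyceric acid 18 (not isolated)
Conditions: NaNO2, aq H2SO4, 0 °C → rt; evaporation; then MeOH, H2SO4 (cat.), reflux
Reagents that add atoms: water, O; methanol, CO
Why: Diazotisation of an α-amino acid replaces N by O with net retention (double inversion through the α-lactone), and Fischer esterification then gives the ester without touching C2.

Step 12
Reactants: 19 methyl (S)-glycerate
Product: 20 methyl (S)-3-(TBSO)-2-hydroxypropanoate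
Conditions: TBSCl (1.05 equiv), imidazole, CH2Cl2, 0 °C
Reagents that add atoms: tert-butyldimethylsilyl chloride, CC(C)(C)[Si](C)(C)Cl
Why: Selective silylation takes the primary hydroxyl, because the secondary one is more hindered and deactivated by the adjacent ester.

Step 13
Reactants: 16 (−)-syringaresinol; 20 methyl (S)-3-(TBSO)-2-hydroxypropanoate
Product: 21 4,4′-bis-O-[(R)-1-methoxycarbonyl-2-(TBSO)ethyl]-(−)-syringaresinol
Conditions: 20 (2.6 equiv), PPh3, DIAD, THF (concentrated), 0 °C → rt
Reagents that add atoms: none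
Why: Double Mitsunobu etherification, in which α-hydroxy esters are among the best secondary alcohols for SN2 displacement of the alkoxyphosphonium ion, so each phenoxide should attack with clean inversion, (S) → (R), and fix both Cβ centres.

Step 14
Reactants: 21 bis-ester
Product: 22 4,4′-bis-O-[(R)-1-formyl-2-(TBSO)ethyl]-(−)-syringaresinol
Conditions: iBu2AlH (2.3 equiv), CH2Cl2, −78 °C; MeOH, then aq potassium sodium tartrate; used crude at once
Reagents that add atoms: none
Why: Partial ester reduction stops at the aldehyde stage because the α-oxygenated aluminium hemiacetal persists at −78 °C until the quench, and the neutral work-up with immediate use protects the enolisable Cβ–H.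

Step 15
Reactants: 23 4-bromo-2-methoxyphenol
Product: 24 1-(benzyloxy)-4-bromo-2-methoxybenzene
Conditions: BnBr, K2CO3, DMF, rt
Reagents that add atoms: benzyl bromide, BrCc1ccccc1
Why: Williamson ether synthesis removes the acidic proton before metalation and installs a group orthogonal to the silyl ethers.

Step 16
Reactants: 24 aryl bromide
Product: 26 4-(benzyloxy)-3-methoxyphenyltitanium triisopropoxide (THF solution), via aryllithium 25 (not isolated)
Conditions: n-BuLi, THF, −78 °C; ClTi(OiPr)3, −78 → −30 °C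
Reagents that add atoms: n-butyllithium, [Li]CCCC (its lithium stays only in 25); chlorotitanium triisopropoxide, CC(C)O[Ti](Cl)(OC(C)C)OC(C)C
Why: Bromine–lithium exchange followed by transmetalation to titanium converts a basic aryllithium into a weakly basic, weakly Lewis acidic aryl donor.

Step 17
Reactants: 22 bis-aldehyde; 26 aryltitanium triisopropoxide (3 equiv)
Product: 27 4,4′-bis-O-[(1S,2R)-1-(4-benzyloxy-3-methoxyphenyl)-1-hydroxy-3-(TBSO)propan-2-yl]-(−)-syringaresinol
Conditions: 26, THF, −78 → −20 °C; aq NH4Cl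
Reagents that add atoms: none
Why: Each formyl group binds one ArTi(OiPr)3 through its carbonyl oxygen only and receives the aryl group by 1,2-addition, the closest known reaction type being the non-chelation-controlled addition of organotitanium triisopropoxides to α-alkoxy aldehydes. Two aryl–Cα bonds and two stereocentres are formed and no ring is closed. Each aldehyde should react in the polar Felkin–Anh conformer, with the Cβ–OAr bond perpendicular to C=O and the aryl group arriving anti to it past Cβ–H, so the (R)-Cβ centre derived from L-serine sets (S)-Cα, which is the anti or erythro relation. The step needs high 1,2-diastereoselectivity at both ends together with retention of the enolisable Cβ–H. The substrate secures the first, since the 2,6-dimethoxyphenyl ether oxygen is crowded and delocalised, the OTBS oxygen is a poor ligand and the alkoxide-saturated titanium is a weak acceptor, so no five- or six-membered chelate competes; the low basicity of 26 secures the second and also suppresses β-elimination of silanolate. The two ends are remote and related by the C2 axis, so they react independently, and a product epimeric at one Cα is an unsymmetrical diastereomer that chromatography should remove.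

Step 18
Reactants: 27 bis-carbinol
Product: 28 the bis(Cα-O-TBS) ether of 27
Conditions: TBSOTf (3 equiv), 2,6-lutidine, CH2Cl2, 0 °C → rt
Reagents that add atoms: tert-butyldimethylsilyl triflate, CC(C)(C)[Si](C)(C)OS(=O)(=O)C(F)(F)F
Why: Silylation with the triflate reaches hindered benzylic alcohols under buffered conditions and removes the two secondary hydroxyls that would otherwise compete as alcohol partners in the later Mitsunobu reaction.

Step 19
Reactants: 28 dibenzyl ether
Product: 29 the C2-symmetric bis(guaiacyl phenol)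
Conditions: H2 (1 atm), 10% Pd/C, EtOAc, rt
Reagents that add atoms: none
Why: Hydrogenolysis of the two aryl benzyl ethers outruns cleavage of the furofuran C7–O bonds and of the benzylic silyl ethers, and the non-acidic, non-protic solvent keeps all four TBS groups in place.

Step 20
Reactants: 29 bis-phenol
Product: 30 mono(phenol O-TBS) ether of 29
Conditions: TBSCl (1.0 equiv), imidazole, DMF, 0 °C
Reagents that add atoms: tert-butyldimethylsilyl chloride, CC(C)(C)[Si](C)(C)Cl
Why: Silylation of one of two equivalent, non-communicating phenols should give a statistical mixture separable by polarity, in which recovered 29 is resubmitted and the bis-ether returns to 29 with K2CO3/MeOH, so the desymmetrisation loses no advanced material.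

Step 21
Reactants: 31 D-serine
Product: 33 methyl (R)-2,3-dihydroxypropanoate, via (R)-glyceric acid 32 (not isolated)
Conditions: NaNO2, aq H2SO4, 0 °C → rt; evaporation; then MeOH, H2SO4 (cat.), reflux
Reagents that add atoms: water, O; methanol, CO
Why: Diazotisation with net retention through the α-lactone, followed by Fischer esterification, gives the mirror image of 19.

Step 22
Reactants: 33 methyl (R)-glycerate
Product: 34 methyl (R)-3-(TBSO)-2-hydroxypropanoate
Conditions: TBSCl (1.05 equiv), imidazole, CH2Cl2, 0 °C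
Reagents that add atoms: tert-butyldimethylsilyl chloride, CC(C)(C)[Si](C)(C)Cl
Why: Selective silylation of the primary hydroxyl follows the same steric and electronic bias as in step 12.

Step 23
Reactants: 30 mono-phenol; 34 methyl (R)-3-(TBSO)-2-hydroxypropanoate
Product: 35 the ether of 30 bearing an (S)-1-methoxycarbonyl-2-(TBSO)ethyl group on the free guaiacyl oxygen
Conditions: 34 (1.5 equiv), PPh3, DIAD, THF, 0 °C → rt
Reagents that add atoms: none
Why: Mitsunobu etherification of the only free hydroxyl, a mono-ortho-substituted phenol, should proceed by SN2 inversion, (R) → (S), and set the outer Cβ.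

Step 24
Reactants: 35 ester
Product: 36 the corresponding (S)-α-aryloxy aldehyde
Conditions: iBu2AlH (1.2 equiv), CH2Cl2, −78 °C; MeOH, then aq potassium sodium tartrate; used crude at once
Reagents that add atoms: none
Why: Partial ester reduction through the cold-stable aluminium hemiacetal gives the aldehyde, and alkyl and aryl silyl ethers are inert to iBu2AlH at −78 °C.

Step 25
Reactants: 23 4-bromo-2-methoxyphenol
Product: 37 (4-bromo-2-methoxyphenoxy)(tert-butyl)dimethylsilane
Conditions: TBSCl, imidazole, DMF, rt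
Reagents that add atoms: tert-butyldimethylsilyl chloride, CC(C)(C)[Si](C)(C)Cl
Why: Phenol silylation gives a metalation-compatible aryl bromide whose protecting group falls in the same final operation as all the others.

Step 26
Reactants: 37 aryl bromide
Product: 39 4-(TBSO)-3-methoxyphenyltitanium triisopropoxide (THF solution), via aryllithium 38 (not isolated)
Conditions: n-BuLi, THF, −78 °C; ClTi(OiPr)3, −78 → −30 °C
Reagents that add atoms: n-butyllithium, [Li]CCCC (its lithium stays only in 38); chlorotitanium triisopropoxide, CC(C)O[Ti](Cl)(OC(C)C)OC(C)C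
Why: Bromine–lithium exchange and transmetalation proceed as in step 16, and the para relation of lithium and OTBS rules out intramolecular silyl migration.

Step 27
Reactants: 36 aldehyde; 39 aryltitanium triisopropoxide (2 equiv)
Product: 40 heptakis-TBS ether of the target with the outer Cα–OH free, outer arm (1R,2S)
Conditions: 39, THF, −78 → −20 °C; aq NH4Cl
Reagents that add atoms: none
Why: Non-chelating Felkin–Anh 1,2-addition, mirror image of step 17, in which the (S)-Cβ centre from D-serine directs the aryl group anti to the Cβ–OAr bond and sets (R)-Cα, again erythro, with no acidic proton left in 36 to consume the reagent.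

Step 28
Reactants: 40 heptasilyl ether
Product: 41 target CNP0316493.2
Conditions: Bu4NF/AcOH (1:1, excess), THF, 0 °C → rt
Reagents that add atoms: none
Why: Fluoride-induced desilylation removes all seven TBS groups, and the acetic acid buffer keeps the freed phenols protonated, so that neither quinone methide formation nor epimerisation at the benzylic carbons can start.

**Compound list**

1 | syringaldehyde | COc1cc(C=O)cc(OC)c1O | starting material
2 | 4-(benzyloxy)-3,5-dimethoxybenzaldehyde | COc1cc(C=O)cc(OC)c1OCc1ccccc1 | intermediate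
3 | mono-tert-butyl succinate (4-tert-butoxy-4-oxobutanoic acid) | CC(C)(C)OC(=O)CCC(=O)O | starting material
4 | (R)-4-benzyloxazolidin-2-one | O=C1N[C@H](Cc2ccccc2)CO1 | starting material
5 | 4-tert-butoxy-4-oxobutanoic pivalic anhydride | CC(C)(C)OC(=O)CCC(=O)OC(=O)C(C)(C)C | intermediate
6 | tert-butyl 4-[(R)-4-benzyl-2-oxooxazolidin-3-yl]-4-oxobutanoate | CC(C)(C)OC(=O)CCC(=O)N1C(=O)OC[C@H]1Cc1ccccc1 | intermediate
7 | Z-dibutylboron enolate of 6 | CCCCB(CCCC)O/C(=C\CC(=O)OC(C)(C)C)N1C(=O)OC[C@H]1Cc1ccccc1 | intermediate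
8 | tert-butyl (3R,4R)-3-[(R)-4-benzyl-2-oxooxazolidine-3-carbonyl]-4-[4-(benzyloxy)-3,5-dimethoxyphenyl]-4-hydroxybutanoate | CC(C)(C)OC(=O)C[C@H]([C@@H](O)c1cc(OC)c(OCc2ccccc2)c(OC)c1)C(=O)N1C(=O)OC[C@H]1Cc1ccccc1 | intermediate
9 | 4-O-TBS ether of 8 (3R,4R) | CC(C)(C)OC(=O)C[C@H]([C@@H](O[Si](C)(C)C(C)(C)C)c1cc(OC)c(OCc2ccccc2)c(OC)c1)C(=O)N1C(=O)OC[C@H]1Cc1ccccc1 | intermediate
10 | tert-butyl (3S,4R)-4-[4-(benzyloxy)-3,5-dimethoxyphenyl]-4-(TBSO)-3-(hydroxymethyl)butanoate | CC(C)(C)OC(=O)C[C@H]([C@@H](O[Si](C)(C)C(C)(C)C)c1cc(OC)c(OCc2ccccc2)c(OC)c1)CO | intermediate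
11 | (S)-4-{(R)-[4-(benzyloxy)-3,5-dimethoxyphenyl](TBSO)methyl}dihydrofuran-2(3H)-one | O=C1C[C@H]([C@@H](O[Si](C)(C)C(C)(C)C)c2cc(OC)c(OCc3ccccc3)c(OC)c2)CO1 | intermediate
12 | lithium enolate of 11 | [Li]OC1=C[C@H]([C@@H](O[Si](C)(C)C(C)(C)C)c2cc(OC)c(OCc3ccccc3)c(OC)c2)CO1 | intermediate
13 | (3R,4S)-3-{[4-(benzyloxy)-3,5-dimethoxyphenyl](hydroxy)methyl}-4-{(R)-[4-(benzyloxy)-3,5-dimethoxyphenyl](TBSO)methyl}dihydrofuran-2(3H)-one, C7′ epimers | O=C1[C@@H](C(O)c2cc(OC)c(OCc3ccccc3)c(OC)c2)[C@H]([C@@H](O[Si](C)(C)C(C)(C)C)c2cc(OC)c(OCc3ccccc3)c(OC)c2)CO1 | intermediate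
14 | (2S,3S)-2-{[4-(benzyloxy)-3,5-dimethoxyphenyl](hydroxy)methyl}-3-{(R)-[4-(benzyloxy)-3,5-dimethoxyphenyl](TBSO)methyl}butane-1,4-diol, C7′ epimers | OC[C@@H](C(O)c1cc(OC)c(OCc2ccccc2)c(OC)c1)[C@H]([C@@H](O[Si](C)(C)C(C)(C)C)c1cc(OC)c(OCc2ccccc2)c(OC)c1)CO | intermediate
15 | 4,4′-di-O-benzyl-(−)-syringaresinol (7R,8S,7′R,8′S) | COc1cc([C@@H]2OC[C@@H]3[C@H]2CO[C@H]3c2cc(OC)c(OCc3ccccc3)c(OC)c2)cc(OC)c1OCc1ccccc1 | intermediate
16 | (−)-syringaresinol (7R,8S,7′R,8′S) | COc1cc([C@@H]2OC[C@@H]3[C@H]2CO[C@H]3c2cc(OC)c(O)c(OC)c2)cc(OC)c1O | intermediate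
17 | L-serine | N[C@@H](CO)C(O)=O | starting material
18 | (S)-glyceric acid | O[C@@H](CO)C(O)=O | intermediate
19 | methyl (S)-2,3-dihydroxypropanoate | COC(=O)[C@@H](O)CO | intermediate
20 | methyl (S)-3-(TBSO)-2-hydroxypropanoate | COC(=O)[C@@H](O)CO[Si](C)(C)C(C)(C)C | intermediate
21 | 4,4′-bis-O-[(R)-1-methoxycarbonyl-2-(TBSO)ethyl]-(−)-syringaresinol | COC(=O)[C@@H](CO[Si](C)(C)C(C)(C)C)Oc1c(OC)cc([C@@H]2OC[C@@H]3[C@H]2CO[C@H]3c2cc(OC)c(O[C@H](CO[Si](C)(C)C(C)(C)C)C(=O)OC)c(OC)c2)cc1OC | intermediate
22 | 4,4′-bis-O-[(R)-1-formyl-2-(TBSO)ethyl]-(−)-syringaresinol | O=C[C@@H](CO[Si](C)(C)C(C)(C)C)Oc1c(OC)cc([C@@H]2OC[C@@H]3[C@H]2CO[C@H]3c2cc(OC)c(O[C@H](CO[Si](C)(C)C(C)(C)C)C=O)c(OC)c2)cc1OC | intermediate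
23 | 4-bromo-2-methoxyphenol | COc1cc(Br)ccc1O | starting material
24 | 1-(benzyloxy)-4-bromo-2-methoxybenzene | COc1cc(Br)ccc1OCc1ccccc1 | intermediate
25 | 4-(benzyloxy)-3-methoxyphenyllithium | COc1cc([Li])ccc1OCc1ccccc1 | intermediate
26 | 4-(benzyloxy)-3-methoxyphenyltitanium triisopropoxide | COc1cc([Ti](OC(C)C)(OC(C)C)OC(C)C)ccc1OCc1ccccc1 | intermediate
27 | 4,4′-bis-O-[(1S,2R)-1-(4-benzyloxy-3-methoxyphenyl)-1-hydroxy-3-(TBSO)propan-2-yl]-(−)-syringaresinol | COc1cc([C@H](O)[C@@H](CO[Si](C)(C)C(C)(C)C)Oc3c(OC)cc([C@@H]4OC[C@@H]5[C@H]4CO[C@H]5c4cc(OC)c(O[C@H](CO[Si](C)(C)C(C)(C)C)[C@@H](O)c5ccc(OCc6ccccc6)c(OC)c5)c(OC)c4)cc3OC)ccc1OCc2ccccc2 | intermediate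
28 | bis(Cα-O-TBS) ether of 27, both arms (1S,2R) | COc1cc([C@H](O[Si](C)(C)C(C)(C)C)[C@@H](CO[Si](C)(C)C(C)(C)C)Oc3c(OC)cc([C@@H]4OC[C@@H]5[C@H]4CO[C@H]5c4cc(OC)c(O[C@H](CO[Si](C)(C)C(C)(C)C)[C@@H](O[Si](C)(C)C(C)(C)C)c5ccc(OCc6ccccc6)c(OC)c5)c(OC)c4)cc3OC)ccc1OCc2ccccc2 | intermediate
29 | bis(guaiacyl phenol) from 28, four alkyl TBS ethers retained | COc1cc([C@H](O[Si](C)(C)C(C)(C)C)[C@@H](CO[Si](C)(C)C(C)(C)C)Oc3c(OC)cc([C@@H]4OC[C@@H]5[C@H]4CO[C@H]5c4cc(OC)c(O[C@H](CO[Si](C)(C)C(C)(C)C)[C@@H](O[Si](C)(C)C(C)(C)C)c5ccc(O)c(OC)c5)c(OC)c4)cc3OC)ccc1O | intermediate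
30 | mono(phenol O-TBS) ether of 29, one guaiacyl phenol free | COc1cc([C@H](O[Si](C)(C)C(C)(C)C)[C@@H](CO[Si](C)(C)C(C)(C)C)Oc3c(OC)cc([C@@H]4OC[C@@H]5[C@H]4CO[C@H]5c4cc(OC)c(O[C@H](CO[Si](C)(C)C(C)(C)C)[C@@H](O[Si](C)(C)C(C)(C)C)c5ccc(O[Si](C)(C)C(C)(C)C)c(OC)c5)c(OC)c4)cc3OC)ccc1O | intermediate
31 | D-serine | N[C@H](CO)C(O)=O | starting material
32 | (R)-glyceric acid | O[C@H](CO)C(O)=O | intermediate
33 | methyl (R)-2,3-dihydroxypropanoate | COC(=O)[C@H](O)CO | intermediate
34 | methyl (R)-3-(TBSO)-2-hydroxypropanoate | COC(=O)[C@H](O)CO[Si](C)(C)C(C)(C)C | intermediate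
35 | ether of 30 with an (S)-1-methoxycarbonyl-2-(TBSO)ethyl group on the guaiacyl oxygen | COC(=O)[C@H](CO[Si](C)(C)C(C)(C)C)Oc2ccc([C@H](O[Si](C)(C)C(C)(C)C)[C@@H](CO[Si](C)(C)C(C)(C)C)Oc3c(OC)cc([C@@H]4OC[C@@H]5[C@H]4CO[C@H]5c4cc(OC)c(O[C@H](CO[Si](C)(C)C(C)(C)C)[C@@H](O[Si](C)(C)C(C)(C)C)c5ccc(O[Si](C)(C)C(C)(C)C)c(OC)c5)c(OC)c4)cc3OC)cc2OC | intermediate
36 | (S)-α-aryloxy aldehyde from 35 | O=C[C@H](CO[Si](C)(C)C(C)(C)C)Oc2ccc([C@H](O[Si](C)(C)C(C)(C)C)[C@@H](CO[Si](C)(C)C(C)(C)C)Oc3c(OC)cc([C@@H]4OC[C@@H]5[C@H]4CO[C@H]5c4cc(OC)c(O[C@H](CO[Si](C)(C)C(C)(C)C)[C@@H](O[Si](C)(C)C(C)(C)C)c5ccc(O[Si](C)(C)C(C)(C)C)c(OC)c5)c(OC)c4)cc3OC)cc2OC | intermediate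
37 | (4-bromo-2-methoxyphenoxy)(tert-butyl)dimethylsilane | COc1cc(Br)ccc1O[Si](C)(C)C(C)(C)C | intermediate
38 | 4-(TBSO)-3-methoxyphenyllithium | COc1cc([Li])ccc1O[Si](C)(C)C(C)(C)C | intermediate
39 | 4-(TBSO)-3-methoxyphenyltitanium triisopropoxide | COc1cc([Ti](OC(C)C)(OC(C)C)OC(C)C)ccc1O[Si](C)(C)C(C)(C)C | intermediate
40 | heptakis-TBS ether of the target, outer arm (1R,2S) with free Cα–OH | COc1cc([C@@H](O)[C@H](CO[Si](C)(C)C(C)(C)C)Oc2ccc([C@H](O[Si](C)(C)C(C)(C)C)[C@@H](CO[Si](C)(C)C(C)(C)C)Oc3c(OC)cc([C@@H]4OC[C@@H]5[C@H]4CO[C@H]5c4cc(OC)c(O[C@H](CO[Si](C)(C)C(C)(C)C)[C@@H](O[Si](C)(C)C(C)(C)C)c5ccc(O[Si](C)(C)C(C)(C)C)c(OC)c5)c(OC)c4)cc3OC)cc2OC)ccc1O[Si](C)(C)C(C)(C)C | intermediate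
41 | CNP0316493.2: core 7R,8S,7′R,8′S; inner arms αS,βR; outer arm αR,βS | COc1cc([C@@H](O)[C@H](CO)Oc2ccc([C@H](O)[C@@H](CO)Oc3c(OC)cc([C@@H]4OC[C@@H]5[C@H]4CO[C@H]5c4cc(OC)c(O[C@H](CO)[C@@H](O)c5ccc(O)c(OC)c5)c(OC)c4)cc3OC)cc2OC)ccc1O | target

**Step count**

Total step count: 28.
Longest linear sequence: 19 steps (2–10, 13, 14, 17–20, 23, 24, 27, 28).

**Steps most likely to fail**

Step 17. Induction may be incomplete at one or both ends, and because both ends must react correctly any leakage counts twice. The aldehyde may also epimerise at Cβ or lose silanolate before the aryl group arrives.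

The fallback sets out from 21 and moves stereocontrol from the substrate to a catalyst.
- Treatment of 21 with MeNH(OMe)·HCl and iPrMgCl in THF at −20 °C should give the bis-Weinreb amide F1.
- Addition of aryllithium 25 at −78 °C should give the bis(aryl ketone) F2 with Cβ intact.
- Noyori asymmetric transfer hydrogenation with RuCl[(R,R)-TsDPEN](p-cymene) in HCO2H/Et3N should deliver hydride to the same face of both aryl ketones. This sets (S)-Cα at each end independently of Cβ.
- The sequence comes back to the route at 27.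

Step 13. The doubly ortho-substituted syringyl phenoxide may capture the alkoxyphosphonium ion too slowly. Alkylation of the reduced azodicarboxylate could then take over, or the reaction could stall after the first etherification.

The fallback sets out from 20 and separates activation from displacement.
- Tf2O and 2,6-lutidine in CH2Cl2 at −78 °C should give methyl (S)-3-(TBSO)-2-(trifluoromethylsulfonyloxy)propanoate F3.
- F3 is displaced by the bis-phenoxide of 16 (Cs2CO3, MeCN, 0 °C) in a direct SN2 reaction with inversion.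
- The sequence comes back to the route at 21.

Step 9. The acid may reopen the newly formed benzylic ethers and drift the aryl groups towards the endo position. A benzylic cation may also be captured by the other electron-rich ring in a Friedel–Crafts sense.

The fallback sets out from 1, replaces steps 1–10 and lets the biomimetic coupling fix the exo,exo geometry.
- Knoevenagel–Doebner condensation of 1 with monoethyl malonate (pyridine, piperidine) should give ethyl (E)-sinapate F4.
- iBu2AlH (excess, toluene, −78 → 0 °C) should give sinapyl alcohol F5.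
- Laccase-catalysed aerobic oxidation (O2, acetate buffer/MeCN) couples two phenoxy radicals at C8–C8′, and the bis-quinone methide closes both rings to racemic syringaresinol F6.
- Preparative chromatography on a cellulose carbamate chiral stationary phase separates the enantiomers.
- The sequence comes back to the route at 16.

**Further compounds**

F1 | step 17 | 4,4′-bis-O-{(R)-1-[methoxy(methyl)carbamoyl]-2-(TBSO)ethyl}-(−)-syringaresinol | CON(C)C(=O)[C@@H](CO[Si](C)(C)C(C)(C)C)Oc1c(OC)cc([C@@H]2OC[C@@H]3[C@H]2CO[C@H]3c2cc(OC)c(O[C@H](CO[Si](C)(C)C(C)(C)C)C(=O)N(C)OC)c(OC)c2)cc1OC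
F2 | step 17 | 4,4′-bis-O-[(R)-1-(4-benzyloxy-3-methoxyphenyl)-1-oxo-3-(TBSO)propan-2-yl]-(−)-syringaresinol | COc1cc(C(=O)[C@@H](CO[Si](C)(C)C(C)(C)C)Oc3c(OC)cc([C@@H]4OC[C@@H]5[C@H]4CO[C@H]5c4cc(OC)c(O[C@H](CO[Si](C)(C)C(C)(C)C)C(=O)c5ccc(OCc6ccccc6)c(OC)c5)c(OC)c4)cc3OC)ccc1OCc2ccccc2
F3 | step 13 | methyl (S)-3-(TBSO)-2-(trifluoromethylsulfonyloxy)propanoate | COC(=O)[C@@H](OS(=O)(=O)C(F)(F)F)CO[Si](C)(C)C(C)(C)C
F4 | step 9 | ethyl (E)-sinapate | CCOC(=O)/C=C/c1cc(OC)c(O)c(OC)c1
F5 | step 9 | (E)-sinapyl alcohol | OC/C=C/c1cc(OC)c(O)c(OC)c1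
F6 | step 9 | racemic syringaresinol (both enantiomers) | COc1cc([C@@H]2OC[C@@H]3[C@H]2CO[C@H]3c2cc(OC)c(O)c(OC)c2)cc(OC)c1O.COc1cc([C@H]2OC[C@H]3[C@@H]2CO[C@@H]3c2cc(OC)c(O)c(OC)c2)cc(OC)c1O
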